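Multiplying a percentage of the charge by the charge gives a concentration, and a concentration is what a solid responds to, so I begin there.

- south: substrate 2.1 M; run made earlier
- flask: substrate 1.5 M; time 1.0 h

- south (time / min: target / %, crystals / %): 5.00: 6.5, 0; 12.0: 15.3, 0.8; 25.0: 27.3, 0; 60.0: 47.4, 15.4

(scatter of a reading: 0.5 percentage points)

- what is said of target includes crystals
- crystals is a solid; its amount is given per volume of the solution
- what was read earlier has a scatter of 0.5 percentage points, one standard deviation
- steps that have been proposed: substrate <-> isomer of the product; substrate <-> target; crystals <-> target

* the target and crystals together standing at 1.0 h, as a percentage of the substrate charged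
* concentration of target in solution at 1.0 h, in percent of saturation

The south run looks nearly the same as the flask, with another charge. If the steps are first order in solution, both convert the same share in the same time, but a saturation limit is a concentration, not a share. South at 25.0 min reads crystals 0%, with target at 27.3%, so I take that last clear concentration as my ceiling:

ceiling = target share × south charge = 0.573 M

crossing share = ceiling / flask charge = 38.2%

I call this upper estimate, read from a crystal reading that carries its scatter, of the share of the charge in target at which crystals begin, the onset of crystallisation, the crossing share. South at 60.0 min stands 20 percentage points above its crossing and reads crystals 15.4%. The flask, if it reaches the same share, stands 9.2 points above its own. I expect fewer crystals in the flask than in south because its crossing share is higher.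

The forecast gives 46.5% and 106%, with “so saturation is about 0.60–0.67 M”; my ceiling is 0.573 M.

    substrate ⇌ isomer of the product (K = 2.30, k = 2.90 × 10⁻⁵ s⁻¹)
    substrate ⇌ target (K = 1.90, k = 2.40 × 10⁻⁴ s⁻¹)
    crystals ⇌ target, rate k3*(cs3 - [target]) while solid is left; crystals form when [target] > cs3 (solubility = 0.540 M, k = 0.00120 s⁻¹)

The flask gives 46.1% and 113%, the second 7.3 points above the forecast. At 0.500 h the flask holds target 30.9%, under the crossing share, with crystals 0%. At 1.00 h its target stands 7.9 points over that share, with crystals 5.29%. The same flask read at 4.0 h holds target 66.4%, which is 28 points over the crossing share, and its crystals stand at 30.2%.

Readings and results were computed with constants of no real substance; the scatter is artificial.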